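A direct plan would keep ring A as a bought benzene ring and add the pyranone to it.
It would take 2,4-dimethoxy-3-methylbenzaldehyde A1 through five operations (CHO to CH3 hydrogenolysis, Rieche formylation, Dakin oxidation, bromination, silylation/retro-Brook shift/triflation) to silylaryl triflate A2.
Fluoride would release aryne A3, which would insert into the acyl C–O bond of docos-2-ynoic acid A4 to give ortho-hydroxyaryl ynone A5; oxa-Michael closure would give dimethoxychromone A6, and BBr3 would free the two phenols.
Weak point, the run-up to A2: five linear steps of redox and functional-group change would only dress a benzene ring as an aryne precursor and would add one methyl carbon of the target.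
Weak point, the aryne insertion: which aryne carbon takes the oxygen would rest on a small inductive bias of one methoxy group against a methyl and a methoxy group, and acyl transfer would have to outrun protonation of the aryl anion at 125 °C.
Weak point, the final double demethylation: two O-methyl groups would be carried through the whole route only to be removed with excess BBr3 from the finished chromone, the C7 ether lying between two methyl groups.

**Retrosynthetic overview**
Ring A is built last, on a finished γ-pyranone, by cutting C7–C8 and C5–C6 (chromone numbering). C8 with its methyl group becomes an ethyl group on C8a, C5 becomes the carbon of an ester on C4a, and C6(CH3)–C7(OH) becomes a propanoyl unit.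
The precursor is the monocyclic ethyl 2-ethyl-6-nonadecyl-4-oxo-4H-pyran-3-carboxylate (7); its pyranone ring closes first, at O1–C2 of the later chromone, by addition of a β-keto ester enol to an ynone.
One anionic operation then joins 7 and propanoyl chloride to the fully substituted phloroglucinol ring, in the manner of a polyketide Claisen cyclisation, and should give the target with both phenols free.
The design has no aryne (no regiochemical question), no O-protecting group (no late demethylation) and no run-up to a dressed arene: three steps from two C3 acid derivatives, one β-keto ester and one alkyl bromide.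

Key step: step 3

Step 1
Reactants: 1 propiolic acid; 2 1-bromononadecane
Product: 3 docos-2-ynoic acid
Conditions: n-BuLi (2.1 equiv), THF/HMPA, −78 °C; then 2, −78 °C to rt; aq. HCl
Reagents that add atoms: none
Why: Double deprotonation gives the dilithio carboxylate acetylide, whose acetylide carbon is the more nucleophilic site and is alkylated by the primary bromide in an SN2 reaction promoted by HMPA.

Step 2
Reactants: 3 docos-2-ynoic acid; 4 ethyl 3-oxopentanoate
Product: 7 ethyl 2-ethyl-6-nonadecyl-4-oxo-4H-pyran-3-carboxylate, via docos-2-ynoyl chloride 5 (not isolated), via ethyl 3-oxo-2-propanoyltetracos-4-ynoate 6 (not isolated)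
Conditions: (COCl)2, DMF (cat.), CH2Cl2, 0 °C to rt, evaporate; 4, MgCl2, pyridine, CH2Cl2, 0 °C to rt; aq. HCl; then TsOH (cat.), toluene, 60 °C
Reagents that add atoms: none
Why: The magnesium chelate of the β-keto ester (soft enolisation) is C-acylated by the ynoyl chloride, and the propanoyl enol oxygen of triacylmethane 6, a better nucleophile than the ester oxygen, adds 6-endo-dig to the ynone β-carbon (oxa-Michael); this is the classical γ-pyranone synthesis from alk-2-ynoyl chlorides and β-keto ester enolates.

Step 3
Reactants: 7 ethyl 2-ethyl-6-nonadecyl-4-oxo-4H-pyran-3-carboxylate; 8 propanoyl chloride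
Product: 10 5,7-dihydroxy-6,8-dimethyl-2-nonadecyl-4H-chromen-4-one, via ethyl 6-nonadecyl-4-oxo-2-(3-oxopentan-2-yl)-4H-pyran-3-carboxylate 9 (not isolated)
Conditions: LiN(SiMe3)2 (2.4 equiv), THF, −78 °C; 8 (1.2 equiv), −78 to −40 °C; LiN(i-Pr)2 (2.5 equiv), −78 to 0 °C; then 1 M HCl
Reagents that add atoms: none
Why: Proposed new method: LiN(SiMe3)2 should remove a proton from the CH2 of the C2 ethyl group, the only position whose anion is conjugated through C2=C3 with both the ester and the C4 carbonyl, and the dienolate should be acylated at that carbon by 8 (bond C7–C8), the acidic product 9 being held as its enolate by the second equivalent of base; LiN(i-Pr)2 should then form the dianion at the terminal CH2 of the new ketone, which attacks the neighbouring ester (bond C5–C6) and expels ethoxide, and the cyclic dione enolises to the 5,7-dihydroxy arene on acidification. The closest known reaction types are the acylation and Claisen cyclisation of ortho-toluate anions to naphthalene-1,3-diols (the acyl-donor counterpart of the Staunton–Weinreb annulation) and the γ-C-acylation of lithium dienolates of vinylogous esters such as 6-methyl-1,3-dioxin-4-ones with acid chlorides; neither has been applied to a 4-pyranone-3-carboxylate. Ring A closes by a 6-exo-trig Dieckmann-type attack of an enolate carbon on an ester carbonyl, made irreversible by aromatisation. No stereocentre is formed in the product, and the single stereocentre of racemic 9 is lost. The step needs C-acylation and not O-acylation of the dienolate, which low temperature, the lithium counter-ion and the irreversible deprotonation of 9 should favour (an O-acylated dienol ester can still pass its acyl group to the carbon of a second dienolate), and it needs C–C closure and not lactonisation through the enolate oxygen, which the far more nucleophilic terminal carbanion of the dianion should secure. The nonadecyl α-CH2 is activated by the C4 carbonyl alone and should not be deprotonated by the weaker base LiN(SiMe3)2 in the first stage.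

**Compound list**
1 | propiolic acid | C#CC(=O)O | starting material
2 | 1-bromononadecane | CCCCCCCCCCCCCCCCCCCBr | starting material
3 | docos-2-ynoic acid | CCCCCCCCCCCCCCCCCCCC#CC(=O)O | intermediate
4 | ethyl 3-oxopentanoate | CCC(=O)CC(=O)OCC | starting material
5 | docos-2-ynoyl chloride | CCCCCCCCCCCCCCCCCCCC#CC(=O)Cl | intermediate
6 | ethyl 3-oxo-2-propanoyltetracos-4-ynoate | CCCCCCCCCCCCCCCCCCCC#CC(=O)C(C(=O)CC)C(=O)OCC | intermediate
7 | ethyl 2-ethyl-6-nonadecyl-4-oxo-4H-pyran-3-carboxylate | CCCCCCCCCCCCCCCCCCCc1cc(=O)c(C(=O)OCC)c(CC)o1 | intermediate
8 | propanoyl chloride | CCC(=O)Cl | starting material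
9 | ethyl 6-nonadecyl-4-oxo-2-(3-oxopentan-2-yl)-4H-pyran-3-carboxylate (racemic) | CCCCCCCCCCCCCCCCCCCc1cc(=O)c(C(=O)OCC)c(C(C)C(=O)CC)o1 | intermediate
10 | 5,7-dihydroxy-6,8-dimethyl-2-nonadecyl-4H-chromen-4-one | CCCCCCCCCCCCCCCCCCCc1cc(=O)c2c(O)c(C)c(O)c(C)c2o1 | target

**Step count**
Total steps: 3. Longest linear sequence: 3 (steps 1 to 3).

**Steps most likely to fail**

1. Step 3 (proposed new method). The dienolate may be acylated on oxygen, the free LiN(SiMe3)2 may consume the acid chloride before the dienolate does, the dianion may form incompletely, or the enolate oxygen of 9 may close onto the ester to give a fused lactone in place of the C5–C6 bond. The fallback uses known chemistry and buys the arene in place of building it; it sets out from acid chloride 5 (made from 3 as in step 2) and comes back at 10. Commercial 2,4,6-trimethoxytoluene would be lithiated between two methoxy groups (n-BuLi, TMEDA, THF, 0 °C) and methylated with MeI to 1,3,5-trimethoxy-2,4-dimethylbenzene F1. Friedel–Crafts acylation of F1 at its only free ring position with 5 (AlCl3, CH2Cl2, −20 to 0 °C) would give 1-(2,4,6-trimethoxy-3,5-dimethylphenyl)docos-2-yn-1-one F2. BBr3 (CH2Cl2, −78 °C to rt) would cleave the three ethers to 1-(2,4,6-trihydroxy-3,5-dimethylphenyl)docos-2-yn-1-one F3. Either of the two equivalent ortho-hydroxyl groups of F3 would then close by 6-endo oxa-Michael addition (K2CO3, acetone, reflux) to 10.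

2. Step 2. The magnesium enolate may add in conjugate fashion to the ynoyl chloride (the path to 2-pyranones), HCl or pyridine may add to the triple bond, or the 6-endo closure of 6 may be slow. The fallback needs no alkyne; it sets out from 4 and comes back at 7. Condensation of 4 with pyrrolidine (TsOH cat., toluene, water separator) would give ethyl (2E)-3-(pyrrolidin-1-yl)pent-2-enoate F4. Icosanoyl chloride and Meldrum's acid (pyridine, CH2Cl2, 0 °C) would give 5-(1-hydroxyicosylidene)-2,2-dimethyl-1,3-dioxane-4,6-dione F5. Thermolysis of F5 in toluene at 110 °C in the presence of F4 would release the acylketene docos-1-ene-1,3-dione F6, which acylates the enamine carbon to give ethyl (2E)-3,5-dioxo-2-[1-(pyrrolidin-1-yl)propylidene]tetracosanoate F7, a push–pull alkene whose geometry is labile and has no bearing on the closure. The diketone enol oxygen of F7 would then add to the enamine carbon with loss of pyrrolidine (TsOH, toluene, 80 °C) to give 7.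

3. Step 1. The dilithio propiolate is a weak nucleophile, so alkylation by the long-chain bromide may be incomplete and elimination of HBr from 2 may compete. The fallback introduces the two alkyne carbons first and the carboxyl carbon second; it sets out from 2 and comes back at 3. Bromide 2 and LiC≡CH·H2NCH2CH2NH2 (DMSO, rt) would give henicos-1-yne F8. Deprotonation of F8 (n-BuLi, THF, −78 °C), carboxylation with CO2 and acidification would give 3.

**Further compounds**
F1 | step 3 | 1,3,5-trimethoxy-2,4-dimethylbenzene | COc1cc(OC)c(C)c(OC)c1C
F2 | step 3 | 1-(2,4,6-trimethoxy-3,5-dimethylphenyl)docos-2-yn-1-one | CCCCCCCCCCCCCCCCCCCC#CC(=O)c1c(OC)c(C)c(OC)c(C)c1OC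
F3 | step 3 | 1-(2,4,6-trihydroxy-3,5-dimethylphenyl)docos-2-yn-1-one | CCCCCCCCCCCCCCCCCCCC#CC(=O)c1c(O)c(C)c(O)c(C)c1O
F4 | step 2 | ethyl (2E)-3-(pyrrolidin-1-yl)pent-2-enoate | CC/C(N1CCCC1)=C\C(=O)OCC
F5 | step 2 | 5-(1-hydroxyicosylidene)-2,2-dimethyl-1,3-dioxane-4,6-dione | CCCCCCCCCCCCCCCCCCCC(O)=C1C(=O)OC(C)(C)OC1=O
F6 | step 2 | docos-1-ene-1,3-dione (icosanoylketene) | CCCCCCCCCCCCCCCCCCCC(=O)C=C=O
F7 | step 2 | ethyl (2E)-3,5-dioxo-2-[1-(pyrrolidin-1-yl)propylidene]tetracosanoate | CCCCCCCCCCCCCCCCCCCC(=O)CC(=O)/C(C(=O)OCC)=C(/CC)N1CCCC1
F8 | step 1 | henicos-1-yne | CCCCCCCCCCCCCCCCCCCC#C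
A1 | direct plan | 2,4-dimethoxy-3-methylbenzaldehyde | COc1ccc(C=O)c(OC)c1C
A2 | direct plan | 2,4-dimethoxy-3,5-dimethyl-6-(trimethylsilyl)phenyl trifluoromethanesulfonate | COc1c(C)c(OC)c(OS(=O)(=O)C(F)(F)F)c([Si](C)(C)C)c1C
A3 | direct plan | 3,5-dimethoxy-4,6-dimethylbenzyne | COC1=C(C)C#CC(OC)=C1C
A4 | direct plan | docos-2-ynoic acid | CCCCCCCCCCCCCCCCCCCC#CC(=O)O
A5 | direct plan | 1-(2-hydroxy-4,6-dimethoxy-3,5-dimethylphenyl)docos-2-yn-1-one | CCCCCCCCCCCCCCCCCCCC#CC(=O)c1c(O)c(C)c(OC)c(C)c1OC
A6 | direct plan | 5,7-dimethoxy-6,8-dimethyl-2-nonadecyl-4H-chromen-4-one | CCCCCCCCCCCCCCCCCCCc1cc(=O)c2c(OC)c(C)c(OC)c(C)c2o1
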